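Assumption: phlorisobutyrophenone and (4S)-limonene 1,2-oxide (cis/trans mixture from (S)-(−)-limonene) are bought as catalogue compounds; C1–C6 are p-menthane ring numbers and Ca is the triketone ring carbon bonded to C2.

**Retrosynthetic overview**
1. Chiral half: (4S)-limonene oxide 1 is cleaved, through diol 2, to keto-aldehyde 3, which carries the only bought stereocentre (C4 of the target).
2. Achiral half: phlorisobutyrophenone 4 is gem-diprenylated with dearomatisation to triketone 5.
3. Key disconnections of the target, read backwards: the C1–C2 ring bond (cathodic reductive cyclisation) and then Ca=C2 (Knoevenagel), giving alkylidene 6 = 3 + 5; forwards this delivers target 7.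
4. Ring order: the dearomatised triketone ring is present first (in 5); the p-menthane cyclohexane ring is formed last, in the electrochemical step, which sets C1 and C2 from C4.

**Route**

Step 1
Reactants: 1 (4S)-limonene 1,2-oxide (cis/trans mixture)
Product: 3 (3S)-6-oxo-3-(prop-1-en-2-yl)heptanal, via limonene diol 2 (not isolated)
Conditions: H5IO6 (1.2 equiv), THF–H2O 4:1, 0 °C to rt, 2 h
Reagents that add atoms: water, O
Why: Acid-promoted trans-diaxial hydrolysis of both epoxide diastereomers converges on diol 2, which periodate cleaves (Malaprade glycol cleavage); the C4 stereocentre is β to the new aldehyde, cannot epimerise, and becomes C3 of 3.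

Step 2
Reactants: 4 phlorisobutyrophenone
Product: 5 3,5-dihydroxy-2-(2-methylpropanoyl)-6,6-bis(3-methylbut-2-en-1-yl)cyclohexa-2,4-dien-1-one
Conditions: NaOMe (3.0 equiv), prenyl bromide (2.1 equiv), MeOH, −10 °C to rt, 4 h; 1 M HCl work-up; NaHCO3 extraction, then chromatography
Reagents that add atoms: prenyl bromide (1-bromo-3-methylbut-2-ene), CC(C)=CCBr
Why: Alkylative dearomatisation of the phloroglucinolate, in which the second C-prenylation competes effectively at the already substituted ring carbon; 5 is a vinylogous acid and is separated from the aromatic 3,5-diprenyl isomer by bicarbonate extraction (expect roughly 30–40 %); no stereocentre is formed.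

Step 3
Reactants: 5 3,5-dihydroxy-2-(2-methylpropanoyl)-6,6-bis(3-methylbut-2-en-1-yl)cyclohexa-2,4-dien-1-one; 3 (3S)-6-oxo-3-(prop-1-en-2-yl)heptanal (1.2 equiv)
Product: 7 3,5-dihydroxy-4-[(1R,2R,5S)-2-hydroxy-2-methyl-5-(prop-1-en-2-yl)cyclohexyl]-2-(2-methylpropanoyl)-6,6-bis(3-methylbut-2-en-1-yl)cyclohexa-2,4-dien-1-one, via alkylidene triketone 6 (not isolated)
Conditions: ethylenediammonium diacetate (10 mol%), MeCN, 0 °C, 30 min; then 2,6-lutidine (1.1 equiv), n-Bu4NBF4 (0.1 M), undivided cell, Mg anode, reticulated vitreous carbon cathode, ca. −1.6 V vs Ag/AgCl, 2.2 F/mol, 0 °C; sat. aq NH4Cl work-up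
Reagents that add atoms: none
Why: Proposed new method: a one-pot Knoevenagel condensation / cathodic reductive cyclisation on an alkylidene β-triketone. The achiral ammonium acetate condenses the aldehyde of 3 with the acidic ring CH of 5 to give the quinone-methide-like alkylidene 6, which should be by far the most easily reduced group (estimated near −1.3 V, against below −2.2 V for the isolated ketone, the aldehyde and the alkenes). Its radical anion has spin at C2 and, with anode-derived Mg2+ bridging a dione oxygen and the ketone oxygen, adds 6-exo to the ketone carbon C1; the resulting triketonyl radical takes the second electron at once, so ring closure is irreversible, and lutidinium is the only (weak) proton donor, which disfavours simple saturation of 6. A chair transition state with the C4 isopropenyl, the planar triketone on C2 and the C1 methyl all equatorial and the Mg-bound oxygen axial sets (1R,2R) from the bought (4S) centre; the C1 epimer is the expected minor product. The closest known reaction type is the Little electroreductive cyclisation of ketone-tethered alkylidene malonates (also Sm(II) ketone–olefin cyclisation and reductive umpolung of quinone methides), which has not been shown for alkylidene triketones or run directly from the aldehyde.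

**Compound list**
1 | (4S)-limonene 1,2-oxide, (4S)-1-methyl-4-(prop-1-en-2-yl)-7-oxabicyclo[4.1.0]heptane, cis/trans mixture at the epoxide | C=C(C)[C@H]1CCC2(C)OC2C1 | starting material
2 | (1R,2R,4S)-1-methyl-4-(prop-1-en-2-yl)cyclohexane-1,2-diol | C=C(C)[C@H]1CC[C@@](C)(O)[C@H](O)C1 | intermediate (not isolated)
3 | (3S)-6-oxo-3-(prop-1-en-2-yl)heptanal | C=C(C)[C@H](CC=O)CCC(C)=O | intermediate
4 | phlorisobutyrophenone, 2-methyl-1-(2,4,6-trihydroxyphenyl)propan-1-one | CC(C)C(=O)c1c(O)cc(O)cc1O | starting material
5 | 3,5-dihydroxy-2-(2-methylpropanoyl)-6,6-bis(3-methylbut-2-en-1-yl)cyclohexa-2,4-dien-1-one | CC(C)C(=O)C1=C(O)C=C(O)C(CC=C(C)C)(CC=C(C)C)C1=O | intermediate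
6 | 5-hydroxy-4-(2-methylpropanoyl)-6,6-bis(3-methylbut-2-en-1-yl)-2-[(3S)-6-oxo-3-(prop-1-en-2-yl)heptylidene]cyclohex-4-ene-1,3-dione (alkylidene geometry not defined) | C=C(C)[C@H](CC=C1C(=O)C(C(=O)C(C)C)=C(O)C(CC=C(C)C)(CC=C(C)C)C1=O)CCC(C)=O | intermediate (not isolated)
7 | 3,5-dihydroxy-4-[(1R,2R,5S)-2-hydroxy-2-methyl-5-(prop-1-en-2-yl)cyclohexyl]-2-(2-methylpropanoyl)-6,6-bis(3-methylbut-2-en-1-yl)cyclohexa-2,4-dien-1-one (terpene unit = (1R,2R,4S)-1-hydroxy-p-menth-8-en-2-yl; isopropenyl, triketone and methyl equatorial, OH axial) | C=C(C)[C@H]1CC[C@@](C)(O)[C@@H](C2=C(O)C(CC=C(C)C)(CC=C(C)C)C(=O)C(C(=O)C(C)C)=C2O)C1 | target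

**Step count**
Total steps: 3. Longest linear sequence: 2 (1 → 3 → 7, or 4 → 5 → 7).

**Steps most likely to fail, with fallbacks**

Step 3 (the proposed new step) is the main risk. The radical anion of 6 may simply be protonated and reduced further to the open-chain saturated compound, 6 may add a second molecule of 5, or the C1 epimer may predominate. The fallback uses known chemistry and sets out from alkylidene triketone 6, made from 3 and 5 exactly as in the first half of step 3. The cold MeCN solution is diluted with THF and added to SmI2 (2.5 equiv) with t-BuOH (2 equiv) and no HMPA at −78 °C. This is a stoichiometric, inner-sphere Sm(II) ketone–olefin reductive cyclisation of the Molander type, in which Sm(III) holds the ketone oxygen and a dione oxygen together while the C1–C2 bond forms. It returns to the route at 7 after NH4Cl work-up and chromatography. New compounds on the way: none F0.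

Step 2 is the next risk, because prenylation gives a mixture of the wanted gem-diprenyl compound with the aromatic 3,5-diprenyl isomer and with triprenyl and O-prenyl products. The fallback sets out from 4 and blocks one ring carbon. NBS (1.0 equiv, THF, −78 °C) gives 1-(3-bromo-2,4,6-trihydroxyphenyl)-2-methylpropan-1-one F1. NaOMe and prenyl bromide (2.1 equiv) in MeOH can then alkylate only the single remaining ring CH, twice, because the brominated carbon is deactivated; this gives 4-bromo-3,5-dihydroxy-2-(2-methylpropanoyl)-6,6-bis(3-methylbut-2-en-1-yl)cyclohexa-2,4-dien-1-one F2. The positive-halogen α-bromo triketone is reduced with aqueous Na2SO3 (or Zn/AcOH) at 0 °C, and the sequence comes back to the route at 5.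

Step 1 is reliable but 3 is sensitive: in acid or on storage it can undergo intramolecular aldol or carbonyl-ene reactions. The fallback sets out from 1 and isolates the crystalline diol 2 (1 % aqueous H2SO4, 0 °C, recrystallised), which stores indefinitely. It is cleaved only when needed under anhydrous, non-acidic Criegee conditions (Pb(OAc)4, K2CO3, CH2Cl2, −20 °C), and the filtered solution of 3 is used directly, so it comes back to the route at 3. New compounds on the way: none F0.

**Further compounds**
F0 | step 3 | none | none
F1 | step 2 | 1-(3-bromo-2,4,6-trihydroxyphenyl)-2-methylpropan-1-one | CC(C)C(=O)c1c(O)cc(O)c(Br)c1O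
F2 | step 2 | 4-bromo-3,5-dihydroxy-2-(2-methylpropanoyl)-6,6-bis(3-methylbut-2-en-1-yl)cyclohexa-2,4-dien-1-one | CC(C)C(=O)C1=C(O)C(Br)=C(O)C(CC=C(C)C)(CC=C(C)C)C1=O
F0 | step 1 | none | none
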